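Ring A of the flavanone (C4a, C5, C6, C7, C8, C8a) bears four adjacent substituents: the C4 carbonyl on C4a, O1 on C8a, the prenyl group on C8 and the ether oxygen on C7. The route cuts this ring at C5–C6 and C4a–C8a into a four-carbon diene, 2-prenylated 1-methoxy-1,3-bis(trimethylsilyloxy)butadiene, and but-3-yn-2-one. Their [4+2] union and loss of methanol deliver the complete 3-prenylated 2,4-dihydroxyacetophenone in one operation, so the prenyl group never has to be introduced onto a preformed arene. Selective O7 propargylation, chromone annulation, semihydrogenation and a rhodium-catalysed asymmetric addition of phenylboronic acid, which sets C2 as S, finish the synthesis.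

Key step: step 4

Assumption: in step 8 the (S,S) enantiomer of the diene ligand is taken, by analogy with its behaviour towards cyclic enones, to direct phenyl to the Re face of C2 (O1 > C3 > H), which gives 2S; if a small trial run shows the opposite sense, the (R,R) ligand is used.

Step 1
Reactants: 1 methyl acetoacetate; 2 prenyl bromide
Product: 3 methyl 2-acetyl-5-methylhex-4-enoate (racemic)
Conditions: NaH, THF, 0 °C to rt (1 in slight excess)
Reagents that add atoms: none
Why: The sodium enolate of the β-keto ester is alkylated at carbon by the primary allylic bromide (acetoacetic ester alkylation, SN2), and a slight excess of 1 limits double alkylation.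

Step 2
Reactants: 3 methyl 2-acetyl-5-methylhex-4-enoate
Product: 4 methyl 2-(3-methylbut-2-enyl)-3-(trimethylsilyloxy)but-2-enoate (E/Z mixture, both usable)
Conditions: Me3SiCl, Et3N, toluene, rt; filter, concentrate
Reagents that add atoms: chlorotrimethylsilane, C[Si](C)(C)Cl
Why: Soft enolisation of the β-keto ester and O-silylation give the conjugated silyl enol ether, the standard first stage in the preparation of 1,3-bis(silyloxy)dienes.

Step 3
Reactants: 4 methyl 2-(3-methylbut-2-enyl)-3-(trimethylsilyloxy)but-2-enoate
Product: 5 1-methoxy-2-(3-methylbut-2-enyl)-1,3-bis(trimethylsilyloxy)buta-1,3-diene (used crude, moisture-sensitive)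
Conditions: LiN(i-Pr)2, THF, −78 °C; Me3SiCl, −78 to 0 °C
Reagents that add atoms: chlorotrimethylsilane, C[Si](C)(C)Cl
Why: The amide base removes a proton from the γ-methyl group, the only site that gives an ester-conjugated dienolate, and O-silylation of that dienolate forms the ketene acetal (second stage of the bis(silyl enol ether) preparation).

Step 4
Reactants: 5 1-methoxy-2-(3-methylbut-2-enyl)-1,3-bis(trimethylsilyloxy)buta-1,3-diene; 6 but-3-yn-2-one
Product: 8 1-[2,4-dihydroxy-3-(3-methylbut-2-enyl)phenyl]ethanone, via cyclohexadiene cycloadduct 7 (not isolated)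
Conditions: toluene, 0 to 50 °C (6 in slight excess); then 1 M HCl, THF, 0 °C
Reagents that add atoms: none
Why: The electron-rich diene 5 and the electron-poor alkyne 6 should combine in a normal-demand Diels–Alder reaction that is strongly asynchronous, in the limit a Mukaiyama–Michael addition followed by ring closure: the unsubstituted CH2 terminus of 5, its most nucleophilic carbon, bonds to the β-carbon of the ynone (C5–C6) and the ketene acetal carbon then bonds to the α-carbon (C4a–C8a). Ring A is closed as a six-membered carbocycle by intermolecular [4+2] annulation of a four-carbon unit with a two-carbon unit, giving 1,4-cyclohexadiene 7, whose methyl silyl ketal collapses on cold acidic work-up with loss of methanol and both silyl groups to the aromatic resorcinol. The closest known reaction type is the benzannulation of 1-alkoxy-1,3-bis(silyloxy)butadienes with acetylenic esters and ketones to 2,4-dihydroxyaryl carbonyl compounds. No stereocentre is formed that survives aromatisation, so the step needs only regioselectivity, which the matched polarisation of both partners secures: acyl ends up ortho to the C8a oxygen and para to the C7 oxygen. The prenyl group sits on the central diene carbon that becomes C8, takes no part in bond formation and is therefore delivered between the two oxygens with no positional ambiguity. Thermal conditions without Lewis acid and a cold, dilute acidic work-up keep the prenyl double bond intact.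

Step 5
Reactants: 8 1-[2,4-dihydroxy-3-(3-methylbut-2-enyl)phenyl]ethanone; 9 3-chloro-3-methylbut-1-yne
Product: 10 1-[2-hydroxy-3-(3-methylbut-2-enyl)-4-(2-methylbut-3-yn-2-yloxy)phenyl]ethanone
Conditions: DBU (1.3 equiv), CuCl2·2H2O (cat.), MeCN, 0 °C
Reagents that add atoms: none
Why: Copper-catalysed propargylic etherification takes place at the free and more acidic 4-OH, because the 2-OH is tied up in a hydrogen bond to the ketone, and 0 °C is far below the temperature of propargyl Claisen rearrangement.

Step 6
Reactants: 10 1-[2-hydroxy-3-(3-methylbut-2-enyl)-4-(2-methylbut-3-yn-2-yloxy)phenyl]ethanone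
Product: 12 8-(3-methylbut-2-enyl)-7-(2-methylbut-3-yn-2-yloxy)chromen-4-one, via enaminone 11 (not isolated)
Conditions: Me2NCH(OMe)2, toluene, 80 °C; concentrate; 2 M HCl, CH2Cl2, rt
Reagents that add atoms: N,N-dimethylformamide dimethyl acetal, COC(OC)N(C)C
Why: Condensation of the methyl ketone with the formamide acetal gives the enaminone, and acid then drives conjugate addition of the 2-OH to the enaminone carbon with loss of dimethylamine, closing the six-membered 4-pyranone ring (O1, C2, C3, C4, C4a, C8a; enaminone route to chromones); with O7 already etherified the acetal cannot methylate a free phenol, and the propargyl ether tolerates 80 °C.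

Step 7
Reactants: 12 8-(3-methylbut-2-enyl)-7-(2-methylbut-3-yn-2-yloxy)chromen-4-one
Product: 13 7-(2-methylbut-3-en-2-yloxy)-8-(3-methylbut-2-enyl)chromen-4-one
Conditions: H2 (1 atm), Pd/CaCO3–Pb(OAc)2, quinoline, EtOAc, rt, stopped at one equivalent of H2
Reagents that add atoms: none
Why: Lindlar semihydrogenation reduces the terminal alkyne to the vinyl group, while the poisoned catalyst leaves the trisubstituted prenyl alkene and the vinylogous-ester C2=C3 bond of the chromone alone.

Step 8
Reactants: 13 7-(2-methylbut-3-en-2-yloxy)-8-(3-methylbut-2-enyl)chromen-4-one; 14 phenylboronic acid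
Product: 15 Griffinone C, (2S)-7-(2-methylbut-3-en-2-yloxy)-8-(3-methylbut-2-enyl)-2-phenyl-2,3-dihydrochromen-4-one
Conditions: 14 (3 equiv), [RhCl(C2H4)2]2 (2.5 mol%), (S,S)-2,5-diphenylbicyclo[2.2.2]octa-2,5-diene (6 mol%), aq. KOH (10 mol%), toluene/H2O, 30 °C
Reagents that add atoms: none
Why: In this Hayashi–Miyaura asymmetric conjugate addition the phenylrhodium species bound to the chiral diene inserts the chromone C2=C3 bond on the Re face of C2, as dictated by the ligand, and protonolysis releases the (2S)-flavanone; the nearly neutral medium at 30 °C spares the tertiary allyl ether and limits ring opening that would erode the C2 configuration.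

Compound list
1 | methyl acetoacetate | COC(=O)CC(C)=O | starting material
2 | prenyl bromide (1-bromo-3-methylbut-2-ene) | CC(C)=CCBr | starting material
3 | methyl 2-acetyl-5-methylhex-4-enoate (racemic) | COC(=O)C(CC=C(C)C)C(C)=O | intermediate
4 | methyl 2-(3-methylbut-2-enyl)-3-(trimethylsilyloxy)but-2-enoate (E/Z mixture) | COC(=O)C(CC=C(C)C)=C(C)O[Si](C)(C)C | intermediate
5 | 1-methoxy-2-(3-methylbut-2-enyl)-1,3-bis(trimethylsilyloxy)buta-1,3-diene (geometric mixture) | C=C(O[Si](C)(C)C)C(CC=C(C)C)=C(OC)O[Si](C)(C)C | intermediate
6 | but-3-yn-2-one | CC(=O)C#C | starting material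
7 | 1-[6-methoxy-5-(3-methylbut-2-enyl)-4,6-bis(trimethylsilyloxy)cyclohexa-1,4-dien-1-yl]ethanone (racemic, not isolated) | CC(=O)C1=CCC(O[Si](C)(C)C)=C(CC=C(C)C)C1(OC)O[Si](C)(C)C | intermediate
8 | 1-[2,4-dihydroxy-3-(3-methylbut-2-enyl)phenyl]ethanone | CC(=O)c1ccc(O)c(CC=C(C)C)c1O | intermediate
9 | 3-chloro-3-methylbut-1-yne | C#CC(C)(C)Cl | starting material
10 | 1-[2-hydroxy-3-(3-methylbut-2-enyl)-4-(2-methylbut-3-yn-2-yloxy)phenyl]ethanone | CC(=O)c1ccc(OC(C)(C)C#C)c(CC=C(C)C)c1O | intermediate
11 | (E)-3-(dimethylamino)-1-[2-hydroxy-3-(3-methylbut-2-enyl)-4-(2-methylbut-3-yn-2-yloxy)phenyl]prop-2-en-1-one (not isolated) | CN(C)/C=C/C(=O)c1ccc(OC(C)(C)C#C)c(CC=C(C)C)c1O | intermediate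
12 | 8-(3-methylbut-2-enyl)-7-(2-methylbut-3-yn-2-yloxy)chromen-4-one | C#CC(C)(C)Oc1ccc2c(c1CC=C(C)C)occc2=O | intermediate
13 | 7-(2-methylbut-3-en-2-yloxy)-8-(3-methylbut-2-enyl)chromen-4-one | C=CC(C)(C)Oc1ccc2c(c1CC=C(C)C)occc2=O | intermediate
14 | phenylboronic acid | OB(O)c1ccccc1 | starting material
15 | Griffinone C, (2S)-7-(2-methylbut-3-en-2-yloxy)-8-(3-methylbut-2-enyl)-2-phenyl-2,3-dihydrochromen-4-one | C=CC(C)(C)Oc1ccc2c(c1CC=C(C)C)O[C@H](c1ccccc1)CC2=O | target

Total step count: 8. Longest linear sequence: 8 steps (1 to 15).

Steps most likely to fail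

Step 4. The substituent on the central diene carbon disfavours the s-cis conformer, so hydrolysis of the diene, oligomerisation of the ynone or arrest at the open-chain Michael stage may outrun ring closure. The fallback gives up ring construction and sets out from 9. Commercial 1-(2,4-dihydroxyphenyl)ethanone (CC(=O)c1ccc(O)cc1O) would be etherified at its 4-OH with 9 (DBU, cat. CuCl2·2H2O, MeCN, 0 °C) to 1-[2-hydroxy-4-(2-methylbut-3-yn-2-yloxy)phenyl]ethanone F1. Semihydrogenation over Pd/CaCO3–Pb(OAc)2 with quinoline would give 1-[2-hydroxy-4-(2-methylbut-3-en-2-yloxy)phenyl]ethanone F2. Heating F2 in N,N-diethylaniline at about 130 °C should bring about an aromatic Claisen rearrangement that places the allyl unit, inverted to prenyl, on the ring. The shift is expected mainly at C3, between the two oxygens, as is usual for 4-allyloxy-2-hydroxyaryl ketones, and the C5 isomer would be removed by chromatography. The fallback returns to the route at 8.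

Step 8. Insertion of the electron-rich chromone may be slow and protodeboronation may consume the boronic acid. Base-mediated reversible opening of the pyranone ring may lower the enantiomeric purity, and heating to force conversion would invite Claisen rearrangement of the tertiary allyl ether towards C6. The fallback sets out from 10 and replaces asymmetric catalysis by ring closure and resolution. Semihydrogenation of 10 over Pd/CaCO3–Pb(OAc)2 with quinoline would give 1-[2-hydroxy-4-(2-methylbut-3-en-2-yloxy)-3-(3-methylbut-2-enyl)phenyl]ethanone F3. Claisen–Schmidt condensation with benzaldehyde (KOH, EtOH, rt) would give the chalcone (E)-1-[2-hydroxy-4-(2-methylbut-3-en-2-yloxy)-3-(3-methylbut-2-enyl)phenyl]-3-phenylprop-2-en-1-one F4. Intramolecular oxa-Michael addition (NaOAc, EtOH, 50 °C, unreacted chalcone recycled) would give racemic 7-(2-methylbut-3-en-2-yloxy)-8-(3-methylbut-2-enyl)-2-phenyl-2,3-dihydrochromen-4-one F5. Preparative HPLC of F5 on a chiral stationary phase would deliver the 2S enantiomer, so the fallback returns to the route at 15.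

Step 5. Etherification of the hindered 4-OH may stay incomplete while the tertiary chloride is lost by elimination, or site selectivity between the two hydroxyls may be poor. The fallback sets out from 8 and installs the tertiary allyl ether directly by allylic substitution, which bypasses steps 5 to 7. Treatment of 8 with Me2NCH(OMe)2 and then aqueous HCl would pass through the enaminone (E)-1-[2,4-dihydroxy-3-(3-methylbut-2-enyl)phenyl]-3-(dimethylamino)prop-2-en-1-one F6 to 7-hydroxy-8-(3-methylbut-2-enyl)chromen-4-one F7. Tsuji–Trost O-allylation of F7 with tert-butyl 2-methylbut-3-en-2-yl carbonate F8 (from 2-methylbut-3-en-2-ol, n-BuLi and di-tert-butyl dicarbonate) and Pd(PPh3)4 in THF at 0 °C should then form the ether. The phenoxide is expected to attack the more substituted allyl terminus as the kinetic pathway, and the reaction would be stopped at full conversion to prevent isomerisation to the linear prenyl ether. The fallback returns to the route at 13.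

Further compounds
F1 | step 4 | 1-[2-hydroxy-4-(2-methylbut-3-yn-2-yloxy)phenyl]ethanone | CC(=O)c1ccc(OC(C)(C)C#C)cc1O
F2 | step 4 | 1-[2-hydroxy-4-(2-methylbut-3-en-2-yloxy)phenyl]ethanone | CC(=O)c1ccc(OC(C)(C)C=C)cc1O
F3 | step 8 | 1-[2-hydroxy-4-(2-methylbut-3-en-2-yloxy)-3-(3-methylbut-2-enyl)phenyl]ethanone | CC(=O)c1ccc(OC(C)(C)C=C)c(CC=C(C)C)c1O
F4 | step 8 | (E)-1-[2-hydroxy-4-(2-methylbut-3-en-2-yloxy)-3-(3-methylbut-2-enyl)phenyl]-3-phenylprop-2-en-1-one | O=C(/C=C/c1ccccc1)c1ccc(OC(C)(C)C=C)c(CC=C(C)C)c1O
F5 | step 8 | racemic 7-(2-methylbut-3-en-2-yloxy)-8-(3-methylbut-2-enyl)-2-phenyl-2,3-dihydrochromen-4-one | C=CC(C)(C)Oc1ccc2c(c1CC=C(C)C)OC(c1ccccc1)CC2=O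
F6 | step 5 | (E)-1-[2,4-dihydroxy-3-(3-methylbut-2-enyl)phenyl]-3-(dimethylamino)prop-2-en-1-one | CN(C)/C=C/C(=O)c1ccc(O)c(CC=C(C)C)c1O
F7 | step 5 | 7-hydroxy-8-(3-methylbut-2-enyl)chromen-4-one | O=c1ccoc2c(CC=C(C)C)c(O)ccc12
F8 | step 5 | tert-butyl 2-methylbut-3-en-2-yl carbonate | C=CC(C)(C)OC(=O)OC(C)(C)C
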